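The route rests on disconnecting the C4–C4a bond of the tetralone. The feature used is that C4 hangs on naphthalene C1', para to the hydroxyl on C4' of the same ring, so a hydroxyl on C4 can leave to give a flat para-quinone methide. On the catechol ring, C4a is the one unsubstituted carbon next to the side chain and is activated from the para position by the C7 oxygen. In one operation a chiral phosphoric acid converts both enantiomers of an open-chain carbinol into that intermediate, closes the saturated six-membered ring and sets C4. The precursor carries a free naphthol, a dibenzylated catechol and the future ketone as a 1,3-dithiane.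

Key step: step 8

Numbering: tetralone atoms are C1 (carbonyl carbon) to C8a; naphthalene atoms carry primes, C1' being bonded to C4.

Remark: TRIP is 3,3'-bis(2,4,6-triisopropylphenyl)-1,1'-binaphthyl-2,2'-diyl hydrogen phosphate; which antipode favours the (4R) product is to be established in a first trial.

Step 1
Reactants: 1 2,3-dihydroxybenzaldehyde
Product: 2 2,3-bis(benzyloxy)benzaldehyde
Conditions: BnBr (2.4 equiv), K2CO3 (3 equiv), DMF, 60 °C
Reagents that add atoms: benzyl bromide, BrCc1ccccc1
Why: Williamson ether synthesis, in which both catechol phenoxides are alkylated by the primary benzylic bromide, the excess reagent and gentle heating driving the chelated 2-hydroxyl to completion.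

Step 2
Reactants: 2 2,3-bis(benzyloxy)benzaldehyde; 3 propane-1,3-dithiol
Product: 4 2-[2,3-bis(benzyloxy)phenyl]-1,3-dithiane
Conditions: 3 (1.1 equiv), BF3·OEt2 (0.2 equiv), CH2Cl2, 0 °C → rt
Reagents that add atoms: none
Why: Lewis-acid-catalysed dithioacetalisation of an aromatic aldehyde, which benzyl aryl ethers tolerate at this temperature.

Step 3
Reactants: 4 2-[2,3-bis(benzyloxy)phenyl]-1,3-dithiane; 5 2-(2-bromoethyl)-1,3-dioxolane
Product: 7 2-[2,3-bis(benzyloxy)phenyl]-2-[2-(1,3-dioxolan-2-yl)ethyl]-1,3-dithiane, via 2-lithiodithiane 6 (not isolated)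
Conditions: n-BuLi (1.1 equiv), THF, −78 → −20 °C; then 5 (1.3 equiv), −78 °C → rt
Reagents that add atoms: none
Why: Corey–Seebach umpolung, in which n-BuLi removes the acidic C2–H of the 2-aryl dithiane and the soft carbanion 6 should displace the primary bromide of 5 by SN2 faster than it eliminates it.

Step 4
Reactants: 7 2-[2,3-bis(benzyloxy)phenyl]-2-[2-(1,3-dioxolan-2-yl)ethyl]-1,3-dithiane
Product: 8 3-{2-[2,3-bis(benzyloxy)phenyl]-1,3-dithian-2-yl}propanal
Conditions: 1 M aq. HCl, THF, 40 °C
Reagents that add atoms: water, O
Why: Acid-catalysed acetal hydrolysis frees the aldehyde, while the dithiane and the benzyl ethers are stable to dilute aqueous Brønsted acid.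

Step 5
Reactants: 9 5-methoxy-1-naphthol
Product: 10 4-bromo-5-methoxynaphthalen-1-ol
Conditions: NBS (1.0 equiv), MeCN, −30 → 0 °C, dark
Reagents that add atoms: N-bromosuccinimide, O=C1CCC(=O)N1Br
Why: Electrophilic aromatic bromination, in which the free hydroxyl is the strongest donor on the naphthalene and NBS in a polar solvent should deliver bromine para to it at C4, as is usual for 1-naphthols.

Step 6
Reactants: 10 4-bromo-5-methoxynaphthalen-1-ol
Product: 11 [(4-bromo-5-methoxynaphthalen-1-yl)oxy]tri(propan-2-yl)silane
Conditions: TIPSCl (1.2 equiv), imidazole (2.5 equiv), DMF, rt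
Reagents that add atoms: chlorotri(propan-2-yl)silane (TIPSCl), CC(C)[Si](Cl)(C(C)C)C(C)C
Why: Silylation of the naphthol removes the acidic proton before the organolithium step, and the bulky triisopropylsilyl group resists attack by butyllithium at silicon.

Step 7
Reactants: 11 [(4-bromo-5-methoxynaphthalen-1-yl)oxy]tri(propan-2-yl)silane; 8 3-{2-[2,3-bis(benzyloxy)phenyl]-1,3-dithian-2-yl}propanal
Product: 14 rac-3-{2-[2,3-bis(benzyloxy)phenyl]-1,3-dithian-2-yl}-1-(4-hydroxy-8-methoxynaphthalen-1-yl)propan-1-ol, via aryllithium 12 (not isolated), via lithium alkoxide 13 (not isolated)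
Conditions: 11 (1.25 equiv), n-BuLi (1.2 equiv), THF, −78 °C; then 8 (1.0 equiv), −78 °C; then TBAF (2.5 equiv), 0 °C; sat. aq. NH4Cl
Reagents that add atoms: none
Why: Bromine–lithium exchange gives aryllithium 12, stabilised by chelation to the peri methoxy group, whose 1,2-addition to aldehyde 8 forms the carbinol as a racemate (acceptable because step 8 erases this centre), and fluoride then cleaves the aryl silyl ether in the same flask; the acid-labile product should be purified on triethylamine-deactivated silica.

Step 8
Reactants: 14 rac-3-{2-[2,3-bis(benzyloxy)phenyl]-1,3-dithian-2-yl}-1-(4-hydroxy-8-methoxynaphthalen-1-yl)propan-1-ol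
Product: 16 (4R)-7,8-bis(benzyloxy)-4-(4-hydroxy-8-methoxynaphthalen-1-yl)-3,4-dihydro-2H-spiro[naphthalene-1,2'-[1,3]dithiane], via para-quinone methide 15 (not isolated)
Conditions: TRIP (10 mol%, enantiomer giving the (4R) product), 5 Å MS, PhMe (0.01 M), −20 °C → rt
Reagents that add atoms: none
Why: Proposed new method: the acid protonates the benzylic hydroxyl of either enantiomer of 14, water leaves with a push from the para naphthol oxygen, and both enantiomers converge on the same planar quinone methide 15, which stays bound to the chiral phosphate through its O–H···O contact; carbon C6 of the bis(benzyloxy)phenyl ring then adds to the exocyclic carbon, and loss of the ring proton to the phosphate restores both aromatic systems and the catalyst. The closest known reaction type is the chiral-phosphoric-acid-catalysed enantioselective 1,6-addition (Friedel–Crafts alkylation) of indoles, naphthols and phenols to para-quinone methides made in situ from racemic para-hydroxybenzylic alcohols; what has not been shown is the intramolecular version with a dialkoxybenzene that gives the catalyst no N–H or O–H to hold. The one ring formed, the saturated ring of the tetralin, closes in a 6-exo-trig mode onto the exocyclic C=C of 15 and creates the C4–C4a bond. The new centre C4 is controlled by the catalyst alone, whose 2,4,6-triisopropylphenyl groups should screen one face of the exocyclic carbon in the hydrogen-bonded ion pair, the earlier carbinol configuration being lost in 15. The step needs enantioface selectivity, helped by the peri methoxy group, which should hold the exocyclic double bond in one geometry with the chain turned away from it, and regioselectivity, secured because C6 is the only free ring carbon that the three-atom tether can reach and lies para to a benzyloxy group. It also needs chemoselectivity against oligomerisation and against trapping by sulfur or by the carbinol oxygen, to be met by high dilution, molecular sieves and the expectation that such sulfonium and ether adducts at a para-hydroxybenzylic carbon re-ionise to 15, while the dithiane keeps C1 free of a deactivating carbonyl.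

Step 9
Reactants: 16 (4R)-7,8-bis(benzyloxy)-4-(4-hydroxy-8-methoxynaphthalen-1-yl)-3,4-dihydro-2H-spiro[naphthalene-1,2'-[1,3]dithiane]
Product: 17 (4R)-7,8-bis(benzyloxy)-4-(4-hydroxy-8-methoxynaphthalen-1-yl)-3,4-dihydronaphthalen-1(2H)-one
Conditions: MeI (15 equiv), CaCO3 (5 equiv), MeCN/H2O (4:1), 45 °C
Reagents that add atoms: water, O
Why: Alkylative dithiane hydrolysis, in which S-methylation makes sulfur a leaving group and water captures the aryl-stabilised thionium ion, while the CaCO3 buffer should keep the medium too weakly basic for O-methylation of the naphthol and leaves C4, which is not α to the new ketone, untouched.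

Step 10
Reactants: 17 (4R)-7,8-bis(benzyloxy)-4-(4-hydroxy-8-methoxynaphthalen-1-yl)-3,4-dihydronaphthalen-1(2H)-one
Product: 18 (4R)-7,8-dihydroxy-4-(4-hydroxy-8-methoxynaphthalen-1-yl)-3,4-dihydronaphthalen-1(2H)-one
Conditions: H2 (1 atm), 10% Pd/C, EtOAc/MeOH, rt
Reagents that add atoms: none
Why: Catalytic hydrogenolysis of the two benzyl aryl ethers, run after all sulfur has been removed, should leave the methyl ether, the aryl ketone and the C4–aryl bonds intact at 1 atm, so the (R) centre is carried through unchanged.

Compound list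
1 | 2,3-dihydroxybenzaldehyde | O=Cc1cccc(O)c1O | starting material
2 | 2,3-bis(benzyloxy)benzaldehyde | O=Cc1cccc(OCc2ccccc2)c1OCc1ccccc1 | intermediate
3 | propane-1,3-dithiol | SCCCS | starting material
4 | 2-[2,3-bis(benzyloxy)phenyl]-1,3-dithiane | C1CSC(SC1)c1cccc(OCc2ccccc2)c1OCc1ccccc1 | intermediate
5 | 2-(2-bromoethyl)-1,3-dioxolane | BrCCC1OCCO1 | starting material
6 | {2-[2,3-bis(benzyloxy)phenyl]-1,3-dithian-2-yl}lithium | [Li]C1(SCCCS1)c1cccc(OCc2ccccc2)c1OCc1ccccc1 | intermediate
7 | 2-[2,3-bis(benzyloxy)phenyl]-2-[2-(1,3-dioxolan-2-yl)ethyl]-1,3-dithiane | C1COC(CCC2(SCCCS2)c2cccc(OCc3ccccc3)c2OCc2ccccc2)O1 | intermediate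
8 | 3-{2-[2,3-bis(benzyloxy)phenyl]-1,3-dithian-2-yl}propanal | O=CCCC1(SCCCS1)c1cccc(OCc2ccccc2)c1OCc1ccccc1 | intermediate
9 | 5-methoxy-1-naphthol | COc1cccc2c(O)cccc12 | starting material
10 | 4-bromo-5-methoxynaphthalen-1-ol | COc1cccc2c(O)ccc(Br)c12 | intermediate
11 | [(4-bromo-5-methoxynaphthalen-1-yl)oxy]tri(propan-2-yl)silane | COc1cccc2c(O[Si](C(C)C)(C(C)C)C(C)C)ccc(Br)c12 | intermediate
12 | {8-methoxy-4-[(triisopropylsilyl)oxy]naphthalen-1-yl}lithium | COc1cccc2c(O[Si](C(C)C)(C(C)C)C(C)C)ccc([Li])c12 | intermediate
13 | lithium rac-3-{2-[2,3-bis(benzyloxy)phenyl]-1,3-dithian-2-yl}-1-{8-methoxy-4-[(triisopropylsilyl)oxy]naphthalen-1-yl}propan-1-olate | COc1cccc2c(O[Si](C(C)C)(C(C)C)C(C)C)ccc(C(O[Li])CCC3(SCCCS3)c3cccc(OCc4ccccc4)c3OCc3ccccc3)c12 | intermediate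
14 | rac-3-{2-[2,3-bis(benzyloxy)phenyl]-1,3-dithian-2-yl}-1-(4-hydroxy-8-methoxynaphthalen-1-yl)propan-1-ol | COc1cccc2c(O)ccc(C(O)CCC3(SCCCS3)c3cccc(OCc4ccccc4)c3OCc3ccccc3)c12 | intermediate
15 | 4-{3-[2-(2,3-bis(benzyloxy)phenyl)-1,3-dithian-2-yl]propylidene}-5-methoxynaphthalen-1(4H)-one (double-bond geometry not fixed in the drawing) | COc1cccc2C(=O)C=CC(=CCCC3(SCCCS3)c3cccc(OCc4ccccc4)c3OCc3ccccc3)c12 | intermediate
16 | (4R)-7,8-bis(benzyloxy)-4-(4-hydroxy-8-methoxynaphthalen-1-yl)-3,4-dihydro-2H-spiro[naphthalene-1,2'-[1,3]dithiane] | COc1cccc2c(O)ccc([C@H]3CCC4(SCCCS4)c4c3ccc(OCc3ccccc3)c4OCc3ccccc3)c12 | intermediate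
17 | (4R)-7,8-bis(benzyloxy)-4-(4-hydroxy-8-methoxynaphthalen-1-yl)-3,4-dihydronaphthalen-1(2H)-one | COc1cccc2c(O)ccc([C@H]3CCC(=O)c4c3ccc(OCc3ccccc3)c4OCc3ccccc3)c12 | intermediate
18 | (4R)-7,8-dihydroxy-4-(4-hydroxy-8-methoxynaphthalen-1-yl)-3,4-dihydronaphthalen-1(2H)-one (CNP0535815.2) | COc1cccc2c(O)ccc([C@H]3CCC(=O)c4c3ccc(O)c4O)c12 | target

Total steps: 10. Longest linear sequence: 8 steps (1, 2, 3, 4, 7, 8, 9, 10); steps 5 and 6 form the short naphthalene branch that joins at step 7.

Steps most likely to fail

Step 8. The closing arene offers the phosphate no second hydrogen bond, so discrimination between the two faces of the quinone methide may be weak and the ring closure may proceed with little asymmetric induction. The fallback sets out from 14 and uses known chemistry. The ring is closed without induction by a catalytic achiral Brønsted acid (diphenyl phosphate or TsOH·H2O, CH2Cl2, 0 °C), the familiar acid-mediated Friedel–Crafts cyclialkylation of a benzylic alcohol, which should give racemic 7,8-bis(benzyloxy)-4-(4-hydroxy-8-methoxynaphthalen-1-yl)-3,4-dihydro-2H-spiro[naphthalene-1,2'-[1,3]dithiane] F1. The enantiomers are then separated by preparative chromatography on a polysaccharide chiral stationary phase (supercritical CO2/MeOH). The (4R) fraction is 16, and the route continues with step 9.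

Step 5. Bromination may lose regiocontrol and spread over C4, C2 and the methoxy-bearing ring, leaving isomers that are hard to separate. The fallback sets out from 9 and replaces steps 5 and 6. The naphthol is silylated first (TIPSCl, imidazole, DMF) to triisopropyl[(5-methoxynaphthalen-1-yl)oxy]silane F2. The methoxy group then serves as a director: peri-lithiation of 1-methoxynaphthalenes with t-BuLi in cyclohexane at rt is known chemistry and should metalate C4 directly, with F2 kept in slight excess so that no t-BuLi remains. This gives aryllithium 12, where the route is rejoined (dilution with THF, aldehyde 8 at −78 °C, then TBAF as in step 7).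

Step 9. S-methylation at the hindered spiro-dithiane may be slow, and prolonged exposure to MeI may lead to competing O-methylation of the free naphthol. The fallback sets out from 16. The naphthol is masked by acetylation (Ac2O, pyridine, DMAP cat., CH2Cl2) to 4-[(4R)-7,8-bis(benzyloxy)-3,4-dihydro-2H-spiro[naphthalene-1,2'-[1,3]dithian]-4-yl]-5-methoxynaphthalen-1-yl acetate F3. The dithiane is then cleaved oxidatively (PhI(OCOCF3)2, MeCN/H2O, 0 °C), which the deactivated naphthyl ester should tolerate, to 4-[(1R)-5,6-bis(benzyloxy)-4-oxo-1,2,3,4-tetrahydronaphthalen-1-yl]-5-methoxynaphthalen-1-yl acetate F4. Methanolysis of the acetate (K2CO3 cat., MeOH, 0 °C) returns the route to 17.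

Further compounds
F1 | step 8 | racemic 7,8-bis(benzyloxy)-4-(4-hydroxy-8-methoxynaphthalen-1-yl)-3,4-dihydro-2H-spiro[naphthalene-1,2'-[1,3]dithiane] | COc1cccc2c(O)ccc(C3CCC4(SCCCS4)c4c3ccc(OCc3ccccc3)c4OCc3ccccc3)c12
F2 | step 5 | triisopropyl[(5-methoxynaphthalen-1-yl)oxy]silane | COc1cccc2c(O[Si](C(C)C)(C(C)C)C(C)C)cccc12
F3 | step 9 | 4-[(4R)-7,8-bis(benzyloxy)-3,4-dihydro-2H-spiro[naphthalene-1,2'-[1,3]dithian]-4-yl]-5-methoxynaphthalen-1-yl acetate | COc1cccc2c(OC(C)=O)ccc([C@H]3CCC4(SCCCS4)c4c3ccc(OCc3ccccc3)c4OCc3ccccc3)c12
F4 | step 9 | 4-[(1R)-5,6-bis(benzyloxy)-4-oxo-1,2,3,4-tetrahydronaphthalen-1-yl]-5-methoxynaphthalen-1-yl acetate | COc1cccc2c(OC(C)=O)ccc([C@H]3CCC(=O)c4c3ccc(OCc3ccccc3)c4OCc3ccccc3)c12
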